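**Strategy.** The tetrahydrofuran oxygen O1 of the furo[3,2-b]pyran-5-one core sits between two allylic carbons, and C2, C3, C3a and C7a all carry their substituents on one ring face. Everything rests on one flask operation that joins a cis-epoxy aldehyde (C3, C3a, C7a and the acrylate arm) to a (Z)-γ-alkoxyallylboronate: allylboration forges C2–C3 and sets both carbinol centres, then acid unmasks the C2 oxygen, which opens the epoxide at allylic C7a with inversion and forges O1–C7a. The epoxide oxygen becomes the lactone oxygen. One catalytic epoxidation thus controls four ring stereocentres; photolactonisation, cross-metathesis and a CBS reduction complete the target.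

Key step: step 6

Remark: locants in the text follow furo[3,2-b]pyran-5-one numbering (O1, C2, C3, C3a, O4, C5, C6, C7, C7a); the side-chain carbinol and benzoate carbons are named by their substituents.

Step 1
Reactants: 1 furan; 2 ethyl diazoacetate
Product: 4 ethyl (2E,4Z)-6-oxohexa-2,4-dienoate, via cyclopropane 3 (not isolated)
Conditions: Rh2(OAc)4 (0.5 mol %), furan as solvent, slow addition of 2, 20 °C, then 12 h at 20 °C
Reagents that add atoms: none
Why: Rhodium-carbenoid cyclopropanation of furan gives the donor–acceptor cyclopropane 3, whose spontaneous electrocyclic ring-opening (furan cyclopropanation–unravelling) should give the dienal with a 4Z alkene (the former ring bond) and a 2E alkene.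

Step 2
Reactants: 4 ethyl (2E,4Z)-6-oxohexa-2,4-dienoate
Product: 5 ethyl (2E,4Z)-6-hydroxyhexa-2,4-dienoate
Conditions: NaBH4, CeCl3·7H2O, MeOH, −40 °C
Reagents that add atoms: none
Why: Luche reduction delivers hydride 1,2 to the aldehyde only and should leave the dienoate and the 4Z geometry untouched.

Step 3
Reactants: 5 ethyl (2E,4Z)-6-hydroxyhexa-2,4-dienoate
Product: 6 ethyl (2E)-3-[(2S,3R)-3-(hydroxymethyl)oxiran-2-yl]prop-2-enoate
Conditions: Ti(OiPr)4 (0.2 equiv), D-(−)-diethyl tartrate (0.24 equiv), t-BuOOH, 4 Å MS, CH2Cl2, −20 °C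
Reagents that add atoms: tert-butyl hydroperoxide, CC(C)(C)OO
Why: Sharpless asymmetric epoxidation is hydroxyl-directed, so only the allylic-alcohol alkene reacts, stereospecifically (Z alkene gives the cis epoxide), and D-(−)-tartrate should set the (2S,3R) configuration, the first two stereocentres of the route.

Step 4
Reactants: 6 ethyl (2E)-3-[(2S,3R)-3-(hydroxymethyl)oxiran-2-yl]prop-2-enoate
Product: 7 ethyl (2E)-3-[(2S,3S)-3-formyloxiran-2-yl]prop-2-enoate
Conditions: Dess–Martin periodinane, NaHCO3, CH2Cl2, 0 °C, used crude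
Reagents that add atoms: none
Why: Dess–Martin oxidation converts the primary alcohol into the aldehyde under buffered conditions that should not epimerise the cis epoxide (the descriptor changes only because the CIP priorities change).

Step 5
Reactants: 8 2-(prop-2-en-1-yloxy)oxane
Product: 10 4,4,5,5-tetramethyl-2-[(2Z)-3-(oxan-2-yloxy)prop-2-en-1-yl]-1,3,2-dioxaborolane, via allyllithium 9 (not isolated)
Conditions: sec-BuLi, THF, −78 °C; then i-PrOB(pin), −78 to 20 °C; aq. NH4Cl
Reagents that add atoms: 2-isopropoxy-4,4,5,5-tetramethyl-1,3,2-dioxaborolane, CC(C)OB1OC(C)(C)C(C)(C)O1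
Why: α-Lithiation of the allyl ether gives the oxygen-chelated Z allyl anion 9, which is borylated at the unsubstituted γ-terminus (the established preparation of (Z)-γ-alkoxyallylboronates).

Step 6
Reactants: 7 ethyl (2E)-3-[(2S,3S)-3-formyloxiran-2-yl]prop-2-enoate; 10 4,4,5,5-tetramethyl-2-[(2Z)-3-(oxan-2-yloxy)prop-2-en-1-yl]-1,3,2-dioxaborolane
Product: 13 ethyl (2E)-3-[(2R,3R,4S,5S)-5-ethenyl-3,4-dihydroxyoxolan-2-yl]prop-2-enoate, via borate adduct 11 (not isolated), via epoxy diol 12 (not isolated)
Conditions: 10 (1.3 equiv), toluene, 4 Å MS, 20 °C, 36 h; then MeOH (10 equiv), CSA (0.3 equiv), CH2Cl2, 0 to 20 °C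
Reagents that add atoms: none
Why: Allylboration of 7 by 10 through a closed six-membered chair transition state (the known γ-alkoxyallylboration of α-oxygenated aldehydes) forms the C2–C3 bond and gives borate 11. The Z geometry of 10 fixes the syn relationship of the two new carbinol centres (C2 and C3), and Felkin–Anh attack anti to the epoxide C–O bond, which Z-γ-substituted allylboronates follow closely, fixes C3 relative to the epoxide. Methanolic CSA then cleaves the THP acetal and the borate, and the freed C2 hydroxyl of 12 opens the protonated cis epoxide at its allylic carbon with inversion (the known acid-catalysed endo cyclisation of hydroxy epoxides at a π-activated carbon), forming the O1–C7a bond. This closes the tetrahydrofuran in the 5-endo mode, the only alternative being a 4-exo closure to an oxetane, and inversion at C7a on a cis epoxide places all four ring substituents on one face. The step needs attack at C7a and not at C3a, secured by ring size and allylic activation, and no participation of the ester, secured by the E geometry of the acrylate, which keeps its carbonyl away from the epoxide.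

Step 7
Reactants: 13 ethyl (2E)-3-[(2R,3R,4S,5S)-5-ethenyl-3,4-dihydroxyoxolan-2-yl]prop-2-enoate
Product: 15 (2S,3R,3aR,7aR)-2-ethenyl-3-hydroxy-2,3,3a,7a-tetrahydro-5H-furo[3,2-b]pyran-5-one, via Z-enoate 14 (not isolated)
Conditions: hν (365 nm), thioxanthone (10 mol %), MeCN, 20 °C; then PPTS (cat.), CH2Cl2, 20 °C
Reagents that add atoms: none
Why: Triplet-sensitised E to Z photoisomerisation of the acyclic enoate is pulled forward because only the Z isomer 14 can lactonise onto the adjacent cis hydroxyl (six-membered ring, whereas the other hydroxyl would need a seven-membered ring), the photolactonisation principle known from coumarin formation.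

Step 8
Reactants: 16 (R)-lactic acid
Product: 17 (2R)-2-(benzoyloxy)propanoic acid
Conditions: BzCl (1.1 equiv), pyridine, CH2Cl2, 0 to 20 °C; aq. HCl work-up
Reagents that add atoms: benzoyl chloride, O=C(Cl)c1ccccc1
Why: O-Acylation of the secondary hydroxyl by the acid chloride (any mixed anhydride at the carboxyl is hydrolysed on work-up) should leave the bought stereocentre untouched.

Step 9
Reactants: 17 (2R)-2-(benzoyloxy)propanoic acid
Product: 19 (2R)-3-oxopent-4-en-2-yl benzoate, via acid chloride 18 (not isolated)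
Conditions: (COCl)2, DMF (cat.), CH2Cl2, 0 °C; then tributyl(vinyl)stannane, PdCl2(PPh3)2 (2 mol %), toluene, 60 °C
Reagents that add atoms: tributyl(vinyl)stannane, C=C[Sn](CCCC)(CCCC)CCCC
Why: Acid chloride formation followed by Stille acylation (oxidative addition of the acyl chloride to zerovalent palladium, vinyl transfer from tin, reductive elimination) builds the vinyl ketone without base, so the α-stereocentre should not enolise.

Step 10
Reactants: 15 (2S,3R,3aR,7aR)-2-ethenyl-3-hydroxy-2,3,3a,7a-tetrahydro-5H-furo[3,2-b]pyran-5-one; 19 (2R)-3-oxopent-4-en-2-yl benzoate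
Product: 20 (2R,4E)-5-[(2S,3R,3aR,7aR)-3-hydroxy-5-oxo-2,3,3a,7a-tetrahydro-5H-furo[3,2-b]pyran-2-yl]-3-oxopent-4-en-2-yl benzoate
Conditions: second-generation Hoveyda–Grubbs catalyst (5 mol %), 19 (3 equiv), CH2Cl2, 40 °C
Reagents that add atoms: none
Why: Olefin cross-metathesis between the terminal alkene of 15 and the electron-poor vinyl ketone 19 should favour the cross product and the E enone under thermodynamic control, while the endocyclic conjugated lactone alkene stays out of the reaction.

Step 11
Reactants: 20 (2R,4E)-5-[(2S,3R,3aR,7aR)-3-hydroxy-5-oxo-2,3,3a,7a-tetrahydro-5H-furo[3,2-b]pyran-2-yl]-3-oxopent-4-en-2-yl benzoate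
Product: 21 (2R,3S,4E)-3-hydroxy-5-[(2S,3R,3aR,7aR)-3-hydroxy-5-oxo-2,3,3a,7a-tetrahydro-5H-furo[3,2-b]pyran-2-yl]pent-4-en-2-yl benzoate
Conditions: (S)-2-methyl-CBS-oxazaborolidine (0.5 equiv), catecholborane (3 equiv), toluene, −78 °C
Reagents that add atoms: none
Why: In the Corey–Bakshi–Shibata reduction the oxazaborolidine–borane complex delivers hydride to one carbonyl face with the alkenyl group as the large substituent, so the (S)-catalyst should give the (S)-carbinol anti to the benzoate by reagent control, while the s-trans unsaturated lactone and the benzoate are inert at −78 °C.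

**Compound list**

1 | furan | c1ccoc1 | starting material
2 | ethyl diazoacetate | CCOC(=O)C=[N+]=[N-] | starting material
3 | ethyl 2-oxabicyclo[3.1.0]hex-3-ene-6-carboxylate (exo, racemic) | CCOC(=O)C1C2C=COC12 | intermediate
4 | ethyl (2E,4Z)-6-oxohexa-2,4-dienoate | CCOC(=O)/C=C/C=C\C=O | intermediate
5 | ethyl (2E,4Z)-6-hydroxyhexa-2,4-dienoate | CCOC(=O)/C=C/C=C\CO | intermediate
6 | ethyl (2E)-3-[(2S,3R)-3-(hydroxymethyl)oxiran-2-yl]prop-2-enoate (cis epoxide) | CCOC(=O)/C=C/[C@@H]1O[C@@H]1CO | intermediate
7 | ethyl (2E)-3-[(2S,3S)-3-formyloxiran-2-yl]prop-2-enoate (cis epoxide) | CCOC(=O)/C=C/[C@@H]1O[C@@H]1C=O | intermediate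
8 | 2-(prop-2-en-1-yloxy)oxane (allyl tetrahydropyranyl ether, racemic) | C=CCOC1CCCCO1 | starting material
9 | [(2Z)-3-(oxan-2-yloxy)prop-2-en-1-yl]lithium | [Li]C/C=C\OC1CCCCO1 | intermediate
10 | 4,4,5,5-tetramethyl-2-[(2Z)-3-(oxan-2-yloxy)prop-2-en-1-yl]-1,3,2-dioxaborolane | CC1(C)OB(C/C=C\OC2CCCCO2)OC1(C)C | intermediate
11 | ethyl (2E)-3-[(2S,3R)-3-[(1R,2S)-2-(oxan-2-yloxy)-1-[(4,4,5,5-tetramethyl-1,3,2-dioxaborolan-2-yl)oxy]but-3-en-1-yl]oxiran-2-yl]prop-2-enoate | C=C[C@H](OC1CCCCO1)[C@@H](OB2OC(C)(C)C(C)(C)O2)[C@H]3O[C@H]3/C=C/C(=O)OCC | intermediate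
12 | ethyl (2E)-3-[(2S,3R)-3-[(1R,2S)-1,2-dihydroxybut-3-en-1-yl]oxiran-2-yl]prop-2-enoate | C=C[C@H](O)[C@@H](O)[C@H]1O[C@H]1/C=C/C(=O)OCC | intermediate
13 | ethyl (2E)-3-[(2R,3R,4S,5S)-5-ethenyl-3,4-dihydroxyoxolan-2-yl]prop-2-enoate (all-cis) | C=C[C@@H]1O[C@H](/C=C/C(=O)OCC)[C@H](O)[C@@H]1O | intermediate
14 | ethyl (2Z)-3-[(2R,3R,4S,5S)-5-ethenyl-3,4-dihydroxyoxolan-2-yl]prop-2-enoate | C=C[C@@H]1O[C@H](/C=C\C(=O)OCC)[C@H](O)[C@@H]1O | intermediate
15 | (2S,3R,3aR,7aR)-2-ethenyl-3-hydroxy-2,3,3a,7a-tetrahydro-5H-furo[3,2-b]pyran-5-one | C=C[C@@H]1O[C@@H]2C=CC(=O)O[C@@H]2[C@@H]1O | intermediate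
16 | (R)-lactic acid | C[C@@H](O)C(=O)O | starting material
17 | (2R)-2-(benzoyloxy)propanoic acid | C[C@@H](OC(=O)c1ccccc1)C(=O)O | intermediate
18 | (2R)-2-(benzoyloxy)propanoyl chloride | C[C@@H](OC(=O)c1ccccc1)C(=O)Cl | intermediate
19 | (2R)-3-oxopent-4-en-2-yl benzoate | C[C@@H](OC(=O)c1ccccc1)C(=O)C=C | intermediate
20 | (2R,4E)-5-[(2S,3R,3aR,7aR)-3-hydroxy-5-oxo-2,3,3a,7a-tetrahydro-5H-furo[3,2-b]pyran-2-yl]-3-oxopent-4-en-2-yl benzoate | C[C@@H](OC(=O)c1ccccc1)C(=O)/C=C/[C@@H]1O[C@@H]2C=CC(=O)O[C@@H]2[C@@H]1O | intermediate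
21 | (2R,3S,4E)-3-hydroxy-5-[(2S,3R,3aR,7aR)-3-hydroxy-5-oxo-2,3,3a,7a-tetrahydro-5H-furo[3,2-b]pyran-2-yl]pent-4-en-2-yl benzoate | C[C@@H](OC(=O)c1ccccc1)[C@@H](O)/C=C/[C@@H]1O[C@@H]2C=CC(=O)O[C@@H]2[C@@H]1O | target

Total step count: 11. Longest linear sequence: 8 steps (steps 1, 2, 3, 4, 6, 7, 10 and 11).

**Steps most likely to fail**

Step 6. The acid-mediated ring closure may be slow or unselective, because the acrylate withdraws electron density from the allylic epoxide carbon, so solvolysis by methanol could compete; face selectivity in the allylboration may also be incomplete. The fallback closes the ring through a π-allylpalladium intermediate instead, which needs the trans epoxide; it sets out from 4 and returns at 13. Iodine-catalysed isomerisation of 4 should give ethyl (2E,4E)-6-oxohexa-2,4-dienoate F1. Luche reduction should give ethyl (2E,4E)-6-hydroxyhexa-2,4-dienoate F2. Sharpless epoxidation with D-(−)-diethyl tartrate should give the trans epoxy alcohol ethyl (2E)-3-[(2R,3R)-3-(hydroxymethyl)oxiran-2-yl]prop-2-enoate F3. Dess–Martin oxidation should give ethyl (2E)-3-[(2R,3S)-3-formyloxiran-2-yl]prop-2-enoate F4. Allylboration with 10 followed by PPTS in MeOH should give the trans epoxy diol ethyl (2E)-3-[(2R,3R)-3-[(1R,2S)-1,2-dihydroxybut-3-en-1-yl]oxiran-2-yl]prop-2-enoate F5. Pd(PPh3)4 in THF should then cyclise F5 to 13 by the known palladium-catalysed cyclisation of hydroxy vinyl epoxides: ionisation by zerovalent palladium and C–O bond formation each go with inversion, so the allylic carbon keeps its configuration, and the ester-bearing allyl terminus is not attacked.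

Step 7. Over-irradiation may sensitise the lactone product, which could then undergo intramolecular [2+2] cycloaddition with the cis-disposed vinyl group; hydrogen abstraction at the allylic ether positions and incomplete E to Z conversion are further risks. The fallback replaces light by an addition–elimination sequence; it sets out from 13 and returns at 15. Conjugate addition of sodium phenylselenolate ((PhSe)2, NaBH4, EtOH) to the enoate and acid-catalysed lactonisation should give the 7-(phenylselanyl)-6,7-dihydro derivative of 15 F6 (ring configuration as in 15, mixture at C7). Oxidation with H2O2 and syn-elimination of the selenoxide away from the oxygen-bearing carbon should then give 15.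

Step 11. Reagent control at the ketone may be poor, since the branched benzoyloxy-bearing substituent competes with the alkenyl group as the large group, and the benzoate may migrate to the new hydroxyl on work-up. The fallback sets the carbinol centre on the small fragment with an enzyme; it sets out from 19 and returns at 21. An enzyme of the ketoreductase class (NADPH-dependent alcohol dehydrogenase, glucose and glucose dehydrogenase for cofactor recycling, pH 7 buffer, screened for the (S)-selective member) should reduce 19 to (2R,3S)-3-hydroxypent-4-en-2-yl benzoate F7. Cross-metathesis of 15 with F7 (second-generation Hoveyda–Grubbs catalyst, CH2Cl2, 40 °C) should then give 21 directly.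

Further compounds
F1 | step 6 | ethyl (2E,4E)-6-oxohexa-2,4-dienoate | CCOC(=O)/C=C/C=C/C=O
F2 | step 6 | ethyl (2E,4E)-6-hydroxyhexa-2,4-dienoate | CCOC(=O)/C=C/C=C/CO
F3 | step 6 | ethyl (2E)-3-[(2R,3R)-3-(hydroxymethyl)oxiran-2-yl]prop-2-enoate | CCOC(=O)/C=C/[C@H]1O[C@@H]1CO
F4 | step 6 | ethyl (2E)-3-[(2R,3S)-3-formyloxiran-2-yl]prop-2-enoate | CCOC(=O)/C=C/[C@H]1O[C@@H]1C=O
F5 | step 6 | ethyl (2E)-3-[(2R,3R)-3-[(1R,2S)-1,2-dihydroxybut-3-en-1-yl]oxiran-2-yl]prop-2-enoate | C=C[C@H](O)[C@@H](O)[C@H]1O[C@@H]1/C=C/C(=O)OCC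
F6 | step 7 | 7-(phenylselanyl)-6,7-dihydro derivative of 15 (mixture at C7) | C=C[C@@H]1O[C@@H]2C([Se]c3ccccc3)CC(=O)O[C@@H]2[C@@H]1O
F7 | step 11 | (2R,3S)-3-hydroxypent-4-en-2-yl benzoate | C[C@@H](OC(=O)c1ccccc1)[C@@H](O)C=C
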